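**Strategy.** Numbering: bicyclo[3.3.1]nonane core with bridgeheads C1 (geranyl, next to C8Me2) and C5, triketone bridge C2–C4, carbon bridge C6–C7(prenyl)–C8 and bridging ketone C9. The route rests on folding an acyclic 3,5-diketo ester in which C1 is already quaternary. In one pot, a Claisen (Dieckmann-type) closure of the diketone dianion joins C5 to C9 (ring A, C1–C2–C3–C4–C5–C9), and tin-mediated loss of a tertiary nitro group at C8 releases a radical that closes C8–C7 onto a dienyl chain. This forms ring B (C1–C8–C7–C6–C5–C9), the prenyl group and the C5/C7 stereocentres. It exploits the C9 ketone shared by both rings and the quaternary C8.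

Key step: step 6

Assumption: the target is one enol tautomer of a rapidly equilibrating β-triketone and is obtained as that mixture; compounds 5 and 10–13 are racemic (12 and 13 are drawn as the enantiomer that is carried on), and which antipode of the chiral diamine in step 8 selects this enantiomer must be found by experiment.

Step 1
Reactants: 1 methyl acetoacetate; 2 geranyl bromide
Product: 3 methyl (4E)-2-acetyl-5,9-dimethyldeca-4,8-dienoate (methyl 2-geranylacetoacetate)
Conditions: NaH, THF, 0 → 20 °C, 1 in excess
Reagents that add atoms: none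
Why: Acetoacetic ester alkylation, in which the sodium enolate displaces the allylic bromide at carbon (SN2) with the E-alkene retained, the excess of 1 suppressing dialkylation; the new centre is racemic and is replaced by a quaternary one in step 2.

Step 2
Reactants: 3 methyl 2-geranylacetoacetate; 4 2-bromo-2-nitropropane
Product: 5 methyl (4E)-2-acetyl-5,9-dimethyl-2-(2-nitropropan-2-yl)deca-4,8-dienoate
Conditions: NaH, THF/DMSO, 20 °C, hν (tungsten lamp), N2
Reagents that add atoms: none
Why: SRN1 (radical-anion chain) C-alkylation of a tertiary β-keto ester enolate by an α-halonitroalkane, a reaction type suited to joining two fully substituted carbons, makes the C1–C8 bond and installs the tertiary nitro group as a latent C8 radical; C1 is formed racemic.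

Step 3
Reactants: 6 methyl 4-oxobutanoate; 7 (3-methylbut-2-en-1-yl)triphenylphosphonium bromide
Product: 8 methyl 7-methylocta-4,6-dienoate (4E/4Z mixture)
Conditions: NaN(SiMe3)2, THF, −78 → 20 °C
Reagents that add atoms: none
Why: Wittig olefination of the aldehyde (the ester is inert) with a semi-stabilised allylic ylide builds the 1,3-diene, and the E/Z mixture at the new alkene is harmless because this geometry is erased in step 6.

Step 4
Reactants: 8 methyl 7-methylocta-4,6-dienoate
Product: 9 N-methoxy-N,7-dimethylocta-4,6-dienamide (4E/4Z mixture)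
Conditions: MeNH(OMe)·HCl, i-PrMgCl, THF, −20 → 0 °C
Reagents that add atoms: N,O-dimethylhydroxylamine hydrochloride, CNOC.Cl
Why: Aminolysis of the methyl ester by the chloromagnesium amide of N,O-dimethylhydroxylamine gives the Weinreb amide, an acyl donor that cannot over-react with an enolate.

Step 5
Reactants: 5 nitro keto ester; 9 Weinreb amide
Product: 10 methyl 2-[(2E)-3,7-dimethylocta-2,6-dien-1-yl]-11-methyl-2-(2-nitropropan-2-yl)-3,5-dioxododeca-8,10-dienoate
Conditions: LiN(i-Pr)2, THF, −78 °C; then 9, −78 → 0 °C; AcOH
Reagents that add atoms: none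
Why: Crossed Claisen-type acylation, in which the only enolisable position of 5 (the acetyl methyl group) gives a lithium enolate that adds to the Weinreb amide to form a chelated adduct collapsing to the 1,3-diketone on acidification.

Step 6
Reactants: 10 acyclic nitro diketo ester
Product: 12 rac-1-geranyl-8,8-dimethyl-7-exo-(3-methylbut-2-en-1-yl)bicyclo[3.3.1]nonane-2,4,9-trione, via monocyclic trione 11 (not isolated)
Conditions: LiN(i-Pr)2 (3.2 equiv), THF, −78 → 0 °C; AcOH; then Bu3SnH (slow addition), AIBN, PhMe, 90 °C (one pot)
Reagents that add atoms: none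
Why: LiN(i-Pr)2 turns the 1,3-diketone into its 1,3-dianion, whose terminal carbon C5 attacks the ester carbonyl C9 held close by quaternary C1 (6-exo-trig Claisen/Dieckmann closure of ring A with loss of methoxide); after acidification, tin radicals cleave the tertiary C–NO2 bond and the C8 radical adds to the near end (C7) of the dienyl chain in a 6-exo-trig closure of ring B, the allylic radical then taking hydrogen from Bu3SnH at its less substituted end (C10) so that the prenyl group appears directly. The closest known reaction types are the biomimetic Claisen cyclisation of 3,5-diketo esters to cyclohexane-1,3,5-triones and the tin hydride denitration–radical cyclisation of tertiary nitroalkanes. C5 is epimerisable through the enol forms of 11, so only the epimer with its side chain cis to the C8 radical can close, which fixes C5 relative to C1. C7 is set by a chair-like transition state with the dienyl residue equatorial, giving the exo substituent on the face of ring B opposite the C2–C4 bridge. The step needs acylation at C5 and not C3 (secured by the dianion, whose terminal carbon is the more nucleophilic), cyclisation faster than reduction or 1,2-acyl shift of the β-keto radical (secured by the activated diene and slow addition of Bu3SnH), and hydrogen transfer to C10 and not C12 (favoured by formation of the trisubstituted alkene).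

Step 7
Reactants: 12 bicyclic trione
Product: 13 rac-1-geranyl-4-methoxy-8,8-dimethyl-7-exo-(3-methylbut-2-en-1-yl)bicyclo[3.3.1]non-3-ene-2,9-dione
Conditions: Me2SO4, K2CO3, acetone, 20 °C
Reagents that add atoms: dimethyl sulfate, COS(=O)(=O)OC
Why: O-Alkylation of the vinylogous acid (enol ether formation) should occur mainly at the less hindered oxygen on C4, remote from the quaternary C1/C8 region, and any 2-methoxy isomer is separated and returned to 12 by LiOH hydrolysis.

Step 8
Reactants: 13 racemic enol ether; 2 geranyl bromide
Product: 14 1,5-digeranyl-4-methoxy-8,8-dimethyl-7-exo-(3-methylbut-2-en-1-yl)bicyclo[3.3.1]non-3-ene-2,9-dione (single enantiomer, configuration of the target)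
Conditions: N,N′-bis(1-phenylethyl)-1,2-diphenylethane-1,2-diamine (0.55 equiv; all four centres of like configuration, whichever enantiomer leads to 14), n-BuLi (1.1 equiv), LiCl, THF, −78 °C; then 2 (0.6 equiv), −78 → −40 °C
Reagents that add atoms: none
Why: Kinetic resolution by enantioselective bridgehead deprotonation with a chiral dilithium diamide, followed by SN2 alkylation of the configurationally locked bridgehead carbanion with retention: the faster-reacting enantiomer of 13 gives 14, unreacted ent-13 is removed by chromatography, and this fixes the absolute configuration of C1, C5 and C7 together.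

Step 9
Reactants: 15 3,4-dihydroxybenzoic acid
Product: 16 tert-butyldimethylsilyl 3,4-bis(tert-butyldimethylsilyloxy)benzoate
Conditions: TBSCl, imidazole, DMF, 20 °C
Reagents that add atoms: tert-butylchlorodimethylsilane, CC(C)(C)[Si](C)(C)Cl
Why: Imidazole-promoted silylation of both phenols and the carboxylic acid protects the catechol in a form that survives organolithium bases and is removed by hydroxide.

Step 10
Reactants: 16 tris-silylated acid
Product: 17 3,4-bis(tert-butyldimethylsilyloxy)benzoyl chloride
Conditions: (COCl)2, DMF (cat.), CH2Cl2, 0 → 20 °C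
Reagents that add atoms: oxalyl chloride, O=C(Cl)C(Cl)=O
Why: Vilsmeier-type activation converts the silyl ester directly into the acid chloride under neutral conditions that leave the aryl silyl ethers intact.

Step 11
Reactants: 14 digeranyl enol ether; 17 aroyl chloride
Product: 18 3-[3,4-bis(tert-butyldimethylsilyloxy)benzoyl]-1,5-digeranyl-4-methoxy-8,8-dimethyl-7-exo-(3-methylbut-2-en-1-yl)bicyclo[3.3.1]non-3-ene-2,9-dione
Conditions: lithium 2,2,6,6-tetramethylpiperidide, THF, −78 °C; then 17, −78 → 0 °C
Reagents that add atoms: none
Why: With both bridgeheads blocked, the hindered amide base lithiates the vinylic C3–H of the vinylogous ester and the vinyllithium is C-acylated by the acid chloride, a known way to introduce the C3 acyl group of such triones without touching any stereocentre.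

Step 12
Reactants: 18 protected aroyl enol ether
Product: 19 target compound CNP0178719.1
Conditions: LiOH, 1,4-dioxane/H2O, 90 °C, degassed; then aq. NaH2PO4
Reagents that add atoms: water, O
Why: Hydroxide adds to C4 of the vinylogous ester and expels methoxide (addition–elimination) while the same medium cleaves both aryl silyl ethers, so the β-triketone catechol is released in one global deprotection without acid, which would cyclise the prenyl groups onto the enol.

**Compound list**

1 | methyl acetoacetate | CC(=O)CC(=O)OC | starting material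
2 | geranyl bromide, (2E)-1-bromo-3,7-dimethylocta-2,6-diene | CC(C)=CCC/C(C)=C/CBr | starting material
3 | methyl (4E)-2-acetyl-5,9-dimethyldeca-4,8-dienoate (racemic) | CC(=O)C(C/C=C(\C)CCC=C(C)C)C(=O)OC | intermediate
4 | 2-bromo-2-nitropropane | CC(C)(Br)[N+](=O)[O-] | starting material
5 | methyl (4E)-2-acetyl-5,9-dimethyl-2-(2-nitropropan-2-yl)deca-4,8-dienoate (racemic) | CC(=O)C(C/C=C(\C)CCC=C(C)C)(C(=O)OC)C(C)(C)[N+](=O)[O-] | intermediate
6 | methyl 4-oxobutanoate | COC(=O)CCC=O | starting material
7 | (3-methylbut-2-en-1-yl)triphenylphosphonium bromide | CC(C)=CC[P+](c1ccccc1)(c1ccccc1)c1ccccc1.[Br-] | starting material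
8 | methyl 7-methylocta-4,6-dienoate (4E/4Z mixture) | COC(=O)CCC=CC=C(C)C | intermediate
9 | N-methoxy-N,7-dimethylocta-4,6-dienamide (4E/4Z mixture) | CON(C)C(=O)CCC=CC=C(C)C | intermediate
10 | methyl 2-[(2E)-3,7-dimethylocta-2,6-dien-1-yl]-11-methyl-2-(2-nitropropan-2-yl)-3,5-dioxododeca-8,10-dienoate (racemic, 8E/8Z mixture) | COC(=O)C(C/C=C(\C)CCC=C(C)C)(C(C)(C)[N+](=O)[O-])C(=O)CC(=O)CCC=CC=C(C)C | intermediate
11 | 2-[(2E)-3,7-dimethylocta-2,6-dien-1-yl]-6-(5-methylhexa-2,4-dien-1-yl)-2-(2-nitropropan-2-yl)cyclohexane-1,3,5-trione (racemic at C1, C5 epimerisable, enolised) | O=C1CC(=O)C(CC=CC=C(C)C)C(=O)C1(C/C=C(\C)CCC=C(C)C)C(C)(C)[N+](=O)[O-] | intermediate (not isolated)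
12 | rac-1-geranyl-8,8-dimethyl-7-exo-(3-methylbut-2-en-1-yl)bicyclo[3.3.1]nonane-2,4,9-trione (prenyl on the face of ring B opposite the C2–C4 bridge; drawn enantiomer is the one carried on) | [C@H]12C[C@@H](CC=C(C)C)C(C)(C)[C@](C/C=C(\C)CCC=C(C)C)(C(=O)CC1=O)C2=O | intermediate
13 | rac-1-geranyl-4-methoxy-8,8-dimethyl-7-exo-(3-methylbut-2-en-1-yl)bicyclo[3.3.1]non-3-ene-2,9-dione (drawn enantiomer is the one carried on) | [C@H]12C[C@@H](CC=C(C)C)C(C)(C)[C@](C/C=C(\C)CCC=C(C)C)(C(=O)C=C1OC)C2=O | intermediate
14 | 1,5-digeranyl-4-methoxy-8,8-dimethyl-7-exo-(3-methylbut-2-en-1-yl)bicyclo[3.3.1]non-3-ene-2,9-dione (single enantiomer, configuration of the target at C1, C5, C7) | CC(C)=CCC/C(C)=C/C[C@]12C[C@@H](CC=C(C)C)C(C)(C)[C@](C/C=C(\C)CCC=C(C)C)(C(=O)C=C1OC)C2=O | intermediate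
15 | 3,4-dihydroxybenzoic acid | OC(=O)c1ccc(O)c(O)c1 | starting material
16 | tert-butyldimethylsilyl 3,4-bis(tert-butyldimethylsilyloxy)benzoate | CC(C)(C)[Si](C)(C)OC(=O)c1ccc(O[Si](C)(C)C(C)(C)C)c(O[Si](C)(C)C(C)(C)C)c1 | intermediate
17 | 3,4-bis(tert-butyldimethylsilyloxy)benzoyl chloride | O=C(Cl)c1ccc(O[Si](C)(C)C(C)(C)C)c(O[Si](C)(C)C(C)(C)C)c1 | intermediate
18 | 3-[3,4-bis(tert-butyldimethylsilyloxy)benzoyl]-1,5-digeranyl-4-methoxy-8,8-dimethyl-7-exo-(3-methylbut-2-en-1-yl)bicyclo[3.3.1]non-3-ene-2,9-dione (single enantiomer) | CC(C)=CCC/C(C)=C/C[C@]12C[C@@H](CC=C(C)C)C(C)(C)[C@](C/C=C(\C)CCC=C(C)C)(C(=O)C(C(=O)c3ccc(O[Si](C)(C)C(C)(C)C)c(O[Si](C)(C)C(C)(C)C)c3)=C1OC)C2=O | intermediate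
19 | CNP0178719.1, 3-(3,4-dihydroxybenzoyl)-1,5-digeranyl-4-hydroxy-8,8-dimethyl-7-exo-(3-methylbut-2-en-1-yl)bicyclo[3.3.1]non-3-ene-2,9-dione | CC(C)=CCC/C(C)=C/C[C@]12C[C@@H](CC=C(C)C)C(C)(C)[C@](C/C=C(\C)CCC=C(C)C)(C(=O)C(C(=O)c3ccc(O)c(O)c3)=C1O)C2=O | target

**Total step count:** 12. **Longest linear sequence:** 8 steps (steps 1, 2, 5, 6, 7, 8, 11, 12).

**Steps most likely to fail**

Step 6. The ring closure of the dianion onto the hindered ester may stay incomplete. The tertiary β-keto radical may be reduced or undergo a 1,2-acyl shift before it cyclises. Hydrogen transfer to the allylic radical may go to the wrong end and move the double bond out of the prenyl position. The fallback separates the two events and uses an activated acceptor. It sets out from 5, whose lithium enolate is acylated with commercial N-methoxy-N-methylpent-4-enamide to give methyl 2-geranyl-2-(2-nitropropan-2-yl)-3,5-dioxonon-8-enoate F1. LiN(i-Pr)2 closes this to the isolated 2-geranyl-2-(2-nitropropan-2-yl)-6-(prop-2-en-1-yl)cyclohexane-1,3,5-trione F2. Cross-metathesis with acrolein (second-generation Hoveyda–Grubbs catalyst) should give (2E)-4-[3-geranyl-3-(2-nitropropan-2-yl)-2,4,6-trioxocyclohexyl]but-2-enal F3. Bu3SnH/AIBN then effects denitration and 6-exo Giese cyclisation onto the enal to give rac-2-[1-geranyl-8,8-dimethyl-2,4,9-trioxobicyclo[3.3.1]nonan-7-yl]acetaldehyde F4. Wittig olefination with isopropylidenetriphenylphosphorane turns the CH2CHO group into prenyl and comes back to the route at 12.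

Step 2. The electron-transfer chain may stall with the hindered, fully substituted enolate, or be diverted to O-alkylation and enolate dimerisation. The fallback inverts the order of the two alkylations. It sets out from 1 and 4: SRN1 coupling of the unhindered sodium enolate of 1 with 4 gives methyl 2-acetyl-3-methyl-3-nitrobutanoate F5. This is then C-geranylated under neutral Tsuji–Trost conditions (geranyl methyl carbonate, Pd(PPh3)4, THF, 20 °C), coming back to the route at 5.

Step 8. The chiral base may discriminate poorly between the two enantiomers of 13, leaving 14 with insufficient enantiomeric purity, or metalation may compete at C3. The fallback replaces kinetic resolution by physical resolution. It sets out from racemic 13, which is separated by preparative HPLC on a chiral stationary phase (amylose tris(3,5-dimethylphenylcarbamate)). The required enantiomer is then geranylated at the bridgehead with achiral LiN(i-Pr)2 and 2, coming back to the route at 14; this fallback makes no compound outside the list (F0).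

Further compounds
F1 | step 6 | methyl 2-[(2E)-3,7-dimethylocta-2,6-dien-1-yl]-2-(2-nitropropan-2-yl)-3,5-dioxonon-8-enoate (racemic) | COC(=O)C(C/C=C(\C)CCC=C(C)C)(C(C)(C)[N+](=O)[O-])C(=O)CC(=O)CCC=C
F2 | step 6 | 2-[(2E)-3,7-dimethylocta-2,6-dien-1-yl]-2-(2-nitropropan-2-yl)-6-(prop-2-en-1-yl)cyclohexane-1,3,5-trione (racemic, enolised) | O=C1CC(=O)C(CC=C)C(=O)C1(C/C=C(\C)CCC=C(C)C)C(C)(C)[N+](=O)[O-]
F3 | step 6 | (2E)-4-[3-geranyl-3-(2-nitropropan-2-yl)-2,4,6-trioxocyclohexyl]but-2-enal (racemic) | O=C/C=C/CC1C(=O)CC(=O)C(C/C=C(\C)CCC=C(C)C)(C(C)(C)[N+](=O)[O-])C1=O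
F4 | step 6 | rac-2-[1-geranyl-8,8-dimethyl-2,4,9-trioxobicyclo[3.3.1]nonan-7-yl]acetaldehyde (7-exo; drawn enantiomer is the one carried on) | [C@H]12C[C@@H](CC=O)C(C)(C)[C@](C/C=C(\C)CCC=C(C)C)(C(=O)CC1=O)C2=O
F5 | step 2 | methyl 2-acetyl-3-methyl-3-nitrobutanoate (racemic) | CC(=O)C(C(=O)OC)C(C)(C)[N+](=O)[O-]
F0 | step 8 | none | none
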